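**Strategy.** The flavone is disconnected at the O1–C8a bond. Ring A then becomes a plain 3,4,5-trimethoxybenzoyl group whose two ortho C–H carbons (the future C8a and C5) are interchangeable through the mirror plane of that ring. An anodic dehydrogenative C–H/O–H coupling between the enol oxygen on the future C2 and either ortho carbon therefore closes the pyranone (ring C) in one operation, with hydrogen as the only co-product. The precursor is an open-chain 1,3-diaryl-1,3-diketone from a crossed Claisen condensation. Its ring B phenol is masked as an electron-poor, oxidation-resistant tosylate that directs closure to ring A and is removed last.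

Key step: step 3

Assumption: methyl 3-hydroxy-4,5-dimethoxybenzoate 1 is taken as a purchasable compound; the 1,3-diketone is drawn in its diketo form although it should exist largely as the enol; the target has no stereocentre.

**Step 1**
Reactants: 1 methyl 3-hydroxy-4,5-dimethoxybenzoate; 2 TsCl (4-toluenesulfonyl chloride)
Product: 3 methyl 4,5-dimethoxy-3-(tosyloxy)benzoate
Conditions: Et3N, DMAP (cat.), CH2Cl2, 0 °C → rt
Reagents that add atoms: 4-toluenesulfonyl chloride (2), Cc1ccc(S(Cl)(=O)=O)cc1
Why: O-sulfonylation of a phenol with a sulfonyl chloride under amine base and nucleophilic catalysis is fast, and the methyl ester and aryl ethers are inert to it.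

**Step 2**
Reactants: 4 3,4,5-trimethoxyacetophenone; 3 methyl 4,5-dimethoxy-3-(tosyloxy)benzoate
Product: 7 1-(3,4,5-trimethoxyphenyl)-3-[4,5-dimethoxy-3-(tosyloxy)phenyl]propane-1,3-dione, via lithium enolate 5 (not isolated), via lithium diketonate 6 (not isolated)
Conditions: LiN(SiMe3)2 (2.2 equiv), THF, −78 °C; then 3, −78 °C → rt; aq. HCl work-up
Reagents that add atoms: none
Why: Crossed Claisen condensation: the preformed lithium enolate 5 is acylated on carbon by the non-enolisable ester 3, the second equivalent of the hindered amide base converts the product into the chelated diketonate 6 and so drives the equilibrium, and the aryl sulfonate is left alone by the non-nucleophilic base at or below room temperature.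

**Step 3**
Reactants: 7 1-(3,4,5-trimethoxyphenyl)-3-[4,5-dimethoxy-3-(tosyloxy)phenyl]propane-1,3-dione
Product: 8 2-[4,5-dimethoxy-3-(tosyloxy)phenyl]-6,7,8-trimethoxy-4H-chromen-4-one
Conditions: undivided cell, glassy carbon anode, Pt cathode, constant current (5 mA cm−2, about 2.1 F mol−1), 2,6-lutidine (2 equiv), Bu4NPF6 (0.1 M), anhydrous HFIP/CH2Cl2 4:1, 0.02 M, rt
Reagents that add atoms: none
Why: Proposed new method: in HFIP with 2,6-lutidine the enol O–H of 7 should be oxidised at the anode by proton-coupled electron transfer to a delocalised 1,3-dicarbonyl radical (at higher potential the trimethoxyphenyl ring itself would give a radical cation), the oxygen on the carbon that carries ring B bonds to an ortho carbon of ring A, and a second electron transfer with loss of the ring proton restores aromaticity and gives the 4-pyranone while protons are reduced to H2 at the Pt cathode. The closest known reaction types are the anodic dehydrogenative lactonisation of 2-arylbenzoic acids to benzocoumarins and anodic C–H/O–H cyclisations to benzoxazoles in fluorinated alcohols; oxidative C–O closure of a 1,3-diketone enol onto its own aroyl ring has not been shown. The one new ring (ring C, bond O1–C8a) closes in a 6-endo-trig mode onto the arene, whereas 5-exo attack at the ipso carbon would give a spiro intermediate that, with no nucleophile present in anhydrous HFIP, should mainly revert. No stereocentre is formed. The step needs closure onto ring A and not ring B: the attacked carbon of ring A has one methoxy group ortho and a second one para to it and its two ortho carbons are equivalent, whereas each ortho carbon of ring B is activated by only one methoxy group and that ring is deactivated by the sulfonate, which itself resists oxidation. Over-oxidation should be limited because 8 has no enol O–H and is oxidised only at a higher potential, so the charge is cut off near 2 F mol−1.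

**Step 4**
Reactants: 8 2-[4,5-dimethoxy-3-(tosyloxy)phenyl]-6,7,8-trimethoxy-4H-chromen-4-one
Product: 10 2-(3-hydroxy-4,5-dimethoxyphenyl)-6,7,8-trimethoxy-4H-chromen-4-one, via potassium phenolate 9 (not isolated)
Conditions: K2CO3 (3 equiv), MeOH, reflux; then 1 M HCl to pH 2, rt
Reagents that add atoms: none
Why: Base-mediated methanolysis of an aryl sulfonate (methoxide attacks the sulfonyl sulfur and the ring B phenoxide 9 leaves) is an established deprotection for tosyl-protected flavones, and the acid work-up recloses by cyclodehydration any pyranone that methoxide has opened at C2.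

**Compound list**
1 | methyl 3-hydroxy-4,5-dimethoxybenzoate | COC(=O)c1cc(O)c(OC)c(OC)c1 | starting material
2 | 4-toluenesulfonyl chloride | Cc1ccc(S(Cl)(=O)=O)cc1 | starting material
3 | methyl 4,5-dimethoxy-3-(tosyloxy)benzoate | COC(=O)c1cc(OC)c(OC)c(OS(=O)(=O)c2ccc(C)cc2)c1 | intermediate
4 | 3,4,5-trimethoxyacetophenone | CC(=O)c1cc(OC)c(OC)c(OC)c1 | starting material
5 | lithium 1-(3,4,5-trimethoxyphenyl)ethen-1-olate | [Li+].[O-]C(=C)c1cc(OC)c(OC)c(OC)c1 | intermediate (not isolated)
6 | lithium (Z)-1-[4,5-dimethoxy-3-(tosyloxy)phenyl]-3-oxo-3-(3,4,5-trimethoxyphenyl)prop-1-en-1-olate | [Li+].COc1cc(C(=O)/C=C(\[O-])c2cc(OC)c(OC)c(OS(=O)(=O)c3ccc(C)cc3)c2)cc(OC)c1OC | intermediate (not isolated)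
7 | 1-(3,4,5-trimethoxyphenyl)-3-[4,5-dimethoxy-3-(tosyloxy)phenyl]propane-1,3-dione | COc1cc(C(=O)CC(=O)c2cc(OC)c(OC)c(OS(=O)(=O)c3ccc(C)cc3)c2)cc(OC)c1OC | intermediate
8 | 2-[4,5-dimethoxy-3-(tosyloxy)phenyl]-6,7,8-trimethoxy-4H-chromen-4-one | COc1cc(-c2cc(=O)c3cc(OC)c(OC)c(OC)c3o2)cc(OS(=O)(=O)c2ccc(C)cc2)c1OC | intermediate
9 | potassium 2,3-dimethoxy-5-(6,7,8-trimethoxy-4-oxo-4H-chromen-2-yl)phenolate | [K+].COc1cc(-c2cc(=O)c3cc(OC)c(OC)c(OC)c3o2)cc([O-])c1OC | intermediate (not isolated)
10 | 2-(3-hydroxy-4,5-dimethoxyphenyl)-6,7,8-trimethoxy-4H-chromen-4-one | COc1cc(-c2cc(=O)c3cc(OC)c(OC)c(OC)c3o2)cc(O)c1OC | target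

**Total steps:** 4. **Longest linear sequence:** 4 steps (1 → 3 → 7 → 8 → 10).

**Steps most likely to fail**

1. Step 3. The dicarbonyl radical may couple intermolecularly through C3. The oxygen may attack the ipso carbon of ring A, leading to a spiro dienone with loss of the para O-methyl group. The electron-rich ring A may also be oxidised further after closure. The fallback uses known chemistry, sets out from 4 (with ester 3) and returns at 8. Ring bromination of 4 with NBS in MeCN at rt would give 1-(2-bromo-3,4,5-trimethoxyphenyl)ethan-1-one F1. Deprotonation with LiN(SiMe3)2 in THF at −78 °C would give lithium 1-(2-bromo-3,4,5-trimethoxyphenyl)ethen-1-olate F2. Claisen condensation of F2 with 3 as in step 2 would give 1-(2-bromo-3,4,5-trimethoxyphenyl)-3-[4,5-dimethoxy-3-(tosyloxy)phenyl]propane-1,3-dione F3. An intramolecular Ullmann-type O-arylation of the diketone enolate (CuI, 1,10-phenanthroline, K2CO3, DMF, 100 °C) would then form the same O1–C8a bond and deliver 8. The bromine atom fixes the site of C–O bond formation, so ring selectivity no longer depends on electronics.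

2. Step 2. The lithium enolate, or the lithium methoxide released during the condensation, may attack the sulfonyl sulfur and strip the tosyl group, or the condensation may stall. The fallback sets out from 3 and returns at 7. Acid-catalysed hydrolysis of the methyl ester (6 M HCl, 1,4-dioxane, 100 °C; aryl sulfonates and aryl methyl ethers tolerate aqueous acid) would give 4,5-dimethoxy-3-(tosyloxy)benzoic acid F4. (COCl)2 with catalytic DMF in CH2Cl2 would give 4,5-dimethoxy-3-(tosyloxy)benzoyl chloride F5. Soft enolisation of ketone 4 with MgBr2·OEt2 and i-Pr2NEt in CH2Cl2 at rt, with C-acylation by F5, would give 7 without any strong base or alkoxide.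

3. Step 4. Cleavage at sulfur may be slow, the freed phenoxide may be O-methylated by the methyl tosylate co-product, or partial opening of the pyranone may give mixtures. The fallback sets out from 8 and returns at 10. Instead of sparing the pyranone it opens it on purpose. Aqueous KOH in 1,4-dioxane at 80 °C would cleave the sulfonate by hydroxide attack at sulfur (no alkylating co-product) and add to C2. Acidification to pH 4 at 0 °C would give 1-(2-hydroxy-3,4,5-trimethoxyphenyl)-3-(3-hydroxy-4,5-dimethoxyphenyl)propane-1,3-dione F6. Cyclodehydration with catalytic H2SO4 in AcOH at 90 °C, the closing stage of a Baker–Venkataraman flavone synthesis, would then give 10.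

**Further compounds**
F1 | step 3 | 1-(2-bromo-3,4,5-trimethoxyphenyl)ethan-1-one | CC(=O)c1cc(OC)c(OC)c(OC)c1Br
F2 | step 3 | lithium 1-(2-bromo-3,4,5-trimethoxyphenyl)ethen-1-olate | [Li+].[O-]C(=C)c1cc(OC)c(OC)c(OC)c1Br
F3 | step 3 | 1-(2-bromo-3,4,5-trimethoxyphenyl)-3-[4,5-dimethoxy-3-(tosyloxy)phenyl]propane-1,3-dione | COc1cc(C(=O)CC(=O)c2cc(OC)c(OC)c(OS(=O)(=O)c3ccc(C)cc3)c2)c(Br)c(OC)c1OC
F4 | step 2 | 4,5-dimethoxy-3-(tosyloxy)benzoic acid | COc1cc(C(=O)O)cc(OS(=O)(=O)c2ccc(C)cc2)c1OC
F5 | step 2 | 4,5-dimethoxy-3-(tosyloxy)benzoyl chloride | COc1cc(C(Cl)=O)cc(OS(=O)(=O)c2ccc(C)cc2)c1OC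
F6 | step 4 | 1-(2-hydroxy-3,4,5-trimethoxyphenyl)-3-(3-hydroxy-4,5-dimethoxyphenyl)propane-1,3-dione | COc1cc(C(=O)CC(=O)c2cc(OC)c(OC)c(OC)c2O)cc(O)c1OC
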